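The product is chains, and their average length is monomer in chains over chains begun.

| flask | free monomer | protic impurity | initiator | remark | time |
|---|---|---|---|---|---|
| dusk | 0.079 M | 1.58 mM | 1.1 mM | run made earlier |  |
| dawn | 0.079 M | 1.58 mM | 2.4 mM | run made earlier |  |
| flask | 0.079 M | 1.58 mM | 1.6 mM |  | 5.0 h |

| run | time / h | monomer in chains / % | free monomer / % |
|---|---|---|---|
| dusk | 1.00 | 2.3 | 97.1 |
| dusk | 2.00 | 4.1 | 94.9 |
| dusk | 3.00 | 5.0 | 91.1 |
| dusk | 4.00 | 7.7 | 91.0 |
| dusk | 5.00 | 8.0 | 89.3 |
| dusk | 6.00 | 10.6 | 87.5 |
| dawn | 0.417 | 2.0 | 97.0 |
| dawn | 1.33 | 4.9 | 93.8 |
| dawn | 2.00 | 8.1 | 90.7 |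
| dawn | 3.00 | 11.1 | 87.5 |
| dawn | 5.00 | 18.2 | 80.3 |
| dawn | 6.00 | 21.2 | 77.3 |

(standard deviation of a reading: 0.5 percentage points)

1. whether the average number of monomer units in a chain (chains begun, living or dead) reaches 3.0 by 5.0 h (yes / no)
2. average number of monomer units in a chain (chains begun, living or dead) at 5.0 h

- the average divides the monomer in chains by the number of chains begun, living and dead together
- the earlier runs were read with a standard deviation of 0.5 percentage points
- the earlier runs do not show the number of chains; that part of a forecast is a guess

1. Bench rule: each initiator begins one chain. Length is then the roof length, c(free monomer)/c(initiator) as charged, times the share of free monomer charged that stands in chains. For the flask the roof is 49.4.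

2. In decimal logarithms the flask's roof stands at 1.69 and the wanted length at 0.477. The difference asks for a share of 6.08%.

3. At 5.00 h the dusk run reads 8.0% under a roof of 71.8, so the rule gives it a length of 5.75. At 5.00 h the dawn run reads 18.2% under a roof of 32.9, so the rule gives it a length of 5.99. The slope of log share against log initiator, the reaction order, reads 1.05, so share and roof nearly cancel. The reckoning here puts the flask midway, at 5.87.

4. The rule stops holding in the flask if protic impurity also begins chains, which the earlier runs do not show either way. In the flask c(protic impurity)/c(initiator) is 0.987, so the count could be twice as large. The roof then falls to 24.8 and the reckoned length to 2.95, beside the wanted 3.0.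

5. The forecast says yes, with length 5.6, a little below the reckoning here: “Either way, 3.0 is probably reached”.

    free monomer + living end → monomer in chains + living end, rate k1*[living end]*[free monomer] (k = 0.00797 /M/s)
    protic impurity + free monomer → quenched substrate (k = 0.00712 /M/s)
    free monomer + initiator → living end + monomer in chains (k = 0.00382 /M/s)
    monomer in chains + living end → free monomer + living end, rate k4*[living end] as long as [monomer in chains] is above zero (k = 2.14 × 10⁻⁴ /s)

The flask gives yes, with length 6.26 at 5.0 h, the wanted length being passed at 2.13 h. At 5.00 h quenched substrate stands at 1.58 mM, with 0.00913% of the protic impurity left from its charge of 1.58 mM. At 50.0 h the flask holds 57.5% of the free monomer charged as monomer in chains, with 0% of the initiator left and living end at 0.00160 M, and the roof 49.4 turns that share into a length of 28.4.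

(The readings were computed with constants of no real substance; scatter was added.)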